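Plan. Locants: ring A = C1(HBr)–C2–C3–C4(OH)(CH3)–C5–C10(CH3); ring B = C5–C6–C7–C8–C9–C10; norbornane = C6, C7, C11 [C(OH)i-Pr], C12, C13, C14, C15 (one-carbon bridge C7–C15–C13).
Enabling feature: in ring A the equatorial C1–Br bond is antiperiplanar to C2–C3, and C3 is α to the carbinol carbon C4. C2–C3 is therefore the bond an enolate carbon C3 makes on opening a C1/C2 bromonium ion, and that ion pair can be generated from an oxygen-bridged surrogate of ring A (C4–O–C2, a δ-lactone turned into its 2-methylene-oxane).
Retrosynthetic cuts, in order: C4–CH3; C2–C3 (1,3 O-to-C shift, ring A closed last); C4=C3H2 (lactone methylenation); C1–Br; C11–OH; C6–C7 and C13–C14 together (intramolecular Diels–Alder); C7–C8 (B-alkyl Suzuki); C5–C10 (Ireland–Claisen).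
Forward order: acyclic C5/C10 diad → tethered 1,2-dialkylcyclopentadiene → one Diels–Alder closes ring B and the norbornene → hydration → temporary δ-lactone → ring A.
Stereochemistry: C5/C10 from an enantioselective Ireland–Claisen rearrangement; C6, C7, C13 from the exo-fused chair-like Diels–Alder tether; C11 by exo-face radical hydration; C1 by catalyst-controlled α-bromination, kept through the bromonium ion; C4 by equatorial addition of a methyl nucleophile.

Key step: step 14

Assumption: the senses of induction of the (R,R)-diazaborolidine (step 3) and of the (2S,5S)-pyrrolidine (step 12) are taken to be those that give the drawn configurations; if either proves opposite, its enantiomer is used.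

Step 1
Reactants: 1 4-(tert-butyldimethylsilyloxy)but-1-yne
Product: 3 (2E)-5-(tert-butyldimethylsilyloxy)-3-methylpent-2-en-1-ol, via alkenylalane 2 (not isolated)
Conditions: Me3Al, Cp2ZrCl2 (cat.), CH2Cl2, 0 °C to rt; then (CH2O)n, THF, rt; aq. work-up
Reagents that add atoms: trimethylaluminium C[Al](C)C; paraformaldehyde (formaldehyde unit) C=O
Why: Zirconium-catalysed syn-carboalumination (Negishi carboalumination) adds CH3 and Al cis across the terminal alkyne with Al on the terminal carbon, and the alkenylalane adds to formaldehyde with retention, so the trisubstituted alkene should form as the E isomer only.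

Step 2
Reactants: 3 (2E)-5-(tert-butyldimethylsilyloxy)-3-methylpent-2-en-1-ol; 4 4-(phenylsulfanyl)butanoic acid
Product: 5 (2E)-5-(tert-butyldimethylsilyloxy)-3-methylpent-2-en-1-yl 4-(phenylsulfanyl)butanoate
Conditions: DCC, DMAP (cat.), CH2Cl2, 0 °C to rt
Reagents that add atoms: none
Why: Steglich esterification of a primary allylic alcohol, in which no stereocentre is formed and the E alkene is not touched.

Step 3
Reactants: 5 (2E)-5-(tert-butyldimethylsilyloxy)-3-methylpent-2-en-1-yl 4-(phenylsulfanyl)butanoate
Product: 7 (2S,3S)-3-[2-(tert-butyldimethylsilyloxy)ethyl]-3-methyl-2-[2-(phenylsulfanyl)ethyl]pent-4-enoic acid, via boron ketene acetal 6 (not isolated)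
Conditions: preformed (R,R)-2-bromo-4,5-diphenyl-1,3-bis{[3,5-bis(trifluoromethyl)phenyl]sulfonyl}-1,3,2-diazaborolidine, Et3N, toluene–hexane, −78 °C, then −20 °C to rt; aq. work-up
Reagents that add atoms: none
Why: Chiral-diazaborolidine-mediated enantioselective Ireland–Claisen rearrangement: the E(O) boron enolate and the E alkene should react through a chair transition state with CH2CH2SPh and CH3 pseudo-axial, which sets the C5/C10 relative configuration (quaternary C10 included), while the C2-symmetric sulfonamide ligand on boron selects the enolate face and hence the absolute configuration.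

Step 4
Reactants: 7 (2S,3S)-3-[2-(tert-butyldimethylsilyloxy)ethyl]-3-methyl-2-[2-(phenylsulfanyl)ethyl]pent-4-enoic acid
Product: 8 methyl (2S,3S)-3-[2-(tert-butyldimethylsilyloxy)ethyl]-3-methyl-2-[2-(phenylsulfanyl)ethyl]pent-4-enoate
Conditions: TMSCHN2, MeOH–toluene, rt
Reagents that add atoms: trimethylsilyldiazomethane C[Si](C)(C)C=[N+]=[N-]
Why: O-Methylation of the carboxylic acid with a diazoalkane under neutral conditions, which should leave thioether and silyl ether untouched and cannot epimerise C5.

Step 5
Reactants: 8 methyl (2S,3S)-3-[2-(tert-butyldimethylsilyloxy)ethyl]-3-methyl-2-[2-(phenylsulfanyl)ethyl]pent-4-enoate; 9 2-iodocyclopent-2-en-1-one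
Product: 11 2-alkylcyclopent-2-enone (C7–C8 bond formed; thioether and methyl ester retained), via B-alkyl-9-BBN borane 10 (not isolated)
Conditions: 9-BBN, THF, 0 °C to rt; then 9, PdCl2(dppf) (cat.), AsPh3, Cs2CO3, DMF–H2O, rt
Reagents that add atoms: none
Why: Anti-Markovnikov hydroboration of the only alkene followed by B-alkyl Suzuki–Miyaura coupling with the α-iodoenone should join C8 to the future diene carbon C7 without touching ester or thioether, and no stereocentre is formed.

Step 6
Reactants: 11 2-alkylcyclopent-2-enone thioether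
Product: 13 vinyl enone (terminal C6=C14 alkene on C5), via sulfoxide 12 (not isolated)
Conditions: NaIO4, MeOH–H2O, 0 °C; then toluene, CaCO3, 110 °C
Reagents that add atoms: none
Why: Periodate oxidation stops at the sulfoxide, and thermal syn-elimination of the alkyl phenyl sulfoxide (sulfoxide pyrolysis; the only β-hydrogens are on C6) should unveil the terminal dienophile only after the hydroboration that it would not have survived.

Step 7
Reactants: 13 vinyl enone
Product: 14 tertiary allylic carbinol (1-isopropyl-2-alkylcyclopent-2-en-1-ol; mixture of carbinol epimers)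
Conditions: i-PrMgCl, CeCl3, THF, −78 °C
Reagents that add atoms: isopropylmagnesium chloride CC(C)[Mg]Cl
Why: Carbonyl addition of an organocerium reagent should go 1,2 at the enone without enolisation or attack on the methyl ester, and the new carbinol centre need not be controlled because it is destroyed in step 8.

Step 8
Reactants: 14 tertiary allylic carbinol
Product: 16 Diels–Alder adduct (ring B fused to the C11=C12 norbornene; C5 methyl ester; C10 methyl plus CH2CH2OTBS), via cyclopentadiene triene 15 (not isolated)
Conditions: PPTS (cat.), toluene, 60 °C; filtration through basic Al2O3; then toluene (high dilution), BHT, 170 °C, sealed tube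
Reagents that add atoms: none
Why: Acid-catalysed dehydration gives the 1,2-dialkylcyclopentadiene, whose rapid [1,5]-hydrogen shifts funnel through the 1-alkyl-2-isopropyl isomer 15, the only one able to undergo the type-1 intramolecular Diels–Alder reaction through the four-atom tether; the tether enforces exo fusion at C6, and a chair-like ring B with the C5 ester equatorial and the dienophile terminus C14 equatorial (not syn-axial to the C10 methyl) selects the diene face, so C6, C7 and C13 should follow from C5 and C10.

Step 9
Reactants: 16 Diels–Alder adduct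
Product: 18 exo tertiary alcohol at C11 (isopropyl endo; TBS ether; methyl ester), via tertiary hydroperoxide 17 (not isolated)
Conditions: Co(acac)2 (cat.), PhSiH3, O2 (1 atm), i-PrOH–CH2Cl2, rt; then PPh3
Reagents that add atoms: dioxygen O=O
Why: Mukaiyama hydration: hydrogen-atom transfer to C12 gives the tertiary C11 radical, which dioxygen should trap on the exo face of the norbornane (the endo face is screened by the endo hydrogens on C6 and C14), and reduction of the hydroperoxide gives the exo alcohol with isopropyl endo.

Step 10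
Reactants: 18 exo tertiary alcohol TBS ether
Product: 19 δ-hydroxy methyl ester (free primary alcohol at C2)
Conditions: TBAF, AcOH, THF, 0 °C
Reagents that add atoms: none
Why: Buffered fluoride cleavage of the primary silyl ether, near neutral so that the tertiary norbornyl alcohol does not ionise and the hydroxy ester, used at once, does not lactonise before oxidation.

Step 11
Reactants: 19 δ-hydroxy methyl ester
Product: 20 aldehyde (C2 = CHO)
Conditions: Dess–Martin periodinane, NaHCO3, CH2Cl2, 0 °C to rt
Reagents that add atoms: none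
Why: Dess–Martin oxidation of the primary alcohol to the aldehyde under buffered conditions, the tertiary alcohol being inert.

Step 12
Reactants: 20 aldehyde
Product: 23 bromo δ-lactone (C4(=O)–O–C2; equatorial Br at C1), via α-bromo aldehyde 21 (not isolated), via bromohydrin ester 22 (not isolated)
Conditions: (2S,5S)-2,5-diphenylpyrrolidine (20 mol %), PhCO2H (cat.), 4,4-dibromo-2,6-di-tert-butylcyclohexa-2,5-dien-1-one, CH2Cl2–pentane, −40 °C; then NaBH4, MeOH, −40 to 0 °C; then PPTS (cat.), toluene, 50 °C
Reagents that add atoms: 4,4-dibromo-2,6-di-tert-butylcyclohexa-2,5-dien-1-one CC(C)(C)C1=CC(Br)(Br)C=C(C(C)(C)C)C1=O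
Why: Enamine-mediated organocatalytic α-bromination: the C2-symmetric pyrrolidine shields one face of the E enamine so bromine should be delivered to C1 under catalyst control, immediate borohydride reduction prevents epimerisation of the α-bromo aldehyde, and acid-catalysed lactonisation of the δ-hydroxy ester closes the temporary oxygen-bridged ring with Br equatorial.

Step 13
Reactants: 23 bromo δ-lactone
Product: 24 2-methylene-oxane enol ether (exocyclic C4=C3H2; O between C4 and C2)
Conditions: Cp2TiMe2 (3 equiv), toluene–THF, 70 °C, dark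
Reagents that add atoms: dimethyltitanocene C[Ti](C)(C1C=CC=C1)C1C=CC=C1
Why: Petasis methylenation (titanium methylidene) converts the lactone carbonyl into the exocyclic enol ether without base, so C5 and the secondary bromide should be untouched.

Step 14
Reactants: 24 2-methylene-oxane enol ether
Product: 25 ring-A bromo ketone (C4=O; equatorial Br at C1)
Conditions: Me2AlCl (3 equiv), CH2Cl2, −78 to 0 °C
Reagents that add atoms: none
Why: Proposed new method: Me2AlCl binds the enol-ether oxygen and the C2–O bond should ionise with anchimeric assistance from the equatorial bromine on C1, which lies antiperiplanar to it, giving a bridged C1/C2 bromonium ion paired with the aluminium enolate of the C4 methyl ketone; rotation about C5–C4 brings the enolate carbon C3 to the place the oxygen left and it opens the bromonium ion at the primary carbon C2, a net 1,3 O-to-C shift. The closest known reactions are the Petasis–Ferrier rearrangement and the aluminium-promoted Ferrier-type carbocyclisation of hex-5-enopyranosides (there an oxocarbenium ion, not a bromonium ion, is the electrophile), together with the solvolytic generation of bromonium ions from β-bromo leaving groups used in bromo-polyene cyclisations. Ring A, the only ring closed, forms in a 6-(enolendo)-exo-tet mode through a chair in which bromine stays equatorial. No new stereocentre is created: C1 keeps its configuration because the C1–Br bond is never broken (the double inversion takes place at the CH2 carbon C2) and C5 and C10 are not touched. The step needs C- rather than O-alkylation and attack at C2 rather than C1: O-return only regenerates 24 whereas C-alkylation is irreversible, and C1 is neopentylic and shielded by the quaternary C10. The non-basic medium also spares the γ-bromo ketone product from 1,3-elimination of HBr.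

Step 15
Reactants: 25 ring-A bromo ketone
Product: 26 target bromo diol CNP0362628.1
Conditions: MeMgBr, CeCl3, THF, −78 °C
Reagents that add atoms: methylmagnesium bromide C[Mg]Br
Why: 1,2-Addition of the weakly basic methylcerium reagent to the ring-A ketone: axial approach to C4 is blocked by the syn-axial C10 methyl, so attack should come from the equatorial direction and give the axial tertiary alcohol (OH cis to the C10 methyl) without enolisation towards the γ-bromide.

Compound list
1 | 4-(tert-butyldimethylsilyloxy)but-1-yne | C#CCCO[Si](C)(C)C(C)(C)C | starting material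
2 | dimethyl[(1E)-4-(tert-butyldimethylsilyloxy)-2-methylbut-1-en-1-yl]alane | C/C(CCO[Si](C)(C)C(C)(C)C)=C\[Al](C)C | intermediate
3 | (2E)-5-(tert-butyldimethylsilyloxy)-3-methylpent-2-en-1-ol | C/C(CCO[Si](C)(C)C(C)(C)C)=C\CO | intermediate
4 | 4-(phenylsulfanyl)butanoic acid | OC(=O)CCCSc1ccccc1 | starting material
5 | (2E)-5-(tert-butyldimethylsilyloxy)-3-methylpent-2-en-1-yl 4-(phenylsulfanyl)butanoate | C/C(CCO[Si](C)(C)C(C)(C)C)=C\COC(=O)CCCSc1ccccc1 | intermediate
6 | E(O) boron ketene acetal of 5 carrying the (R,R)-bis-sulfonyl diazaborolidine | C/C(CCO[Si](C)(C)C(C)(C)C)=C\CO/C(OB1N(S(=O)(=O)c2cc(C(F)(F)F)cc(C(F)(F)F)c2)[C@H](c2ccccc2)[C@@H](c2ccccc2)N1S(=O)(=O)c1cc(C(F)(F)F)cc(C(F)(F)F)c1)=C\CCSc1ccccc1 | intermediate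
7 | (2S,3S)-3-[2-(tert-butyldimethylsilyloxy)ethyl]-3-methyl-2-[2-(phenylsulfanyl)ethyl]pent-4-enoic acid | C=C[C@](C)(CCO[Si](C)(C)C(C)(C)C)[C@H](CCSc1ccccc1)C(=O)O | intermediate
8 | methyl (2S,3S)-3-[2-(tert-butyldimethylsilyloxy)ethyl]-3-methyl-2-[2-(phenylsulfanyl)ethyl]pent-4-enoate | C=C[C@](C)(CCO[Si](C)(C)C(C)(C)C)[C@H](CCSc1ccccc1)C(=O)OC | intermediate
9 | 2-iodocyclopent-2-en-1-one | O=C1CCC=C1I | starting material
10 | B-alkyl-9-borabicyclo[3.3.1]nonane from 8 (boron on the former vinyl terminus) | B1(CC[C@](C)(CCO[Si](C)(C)C(C)(C)C)[C@H](CCSc2ccccc2)C(=O)OC)C2CCCC1CCC2 | intermediate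
11 | methyl 3-[2-(tert-butyldimethylsilyloxy)ethyl]-3-methyl-5-(5-oxocyclopent-1-en-1-yl)-2-[2-(phenylsulfanyl)ethyl]pentanoate (stereocentres as in 8) | O=C1CCC=C1CC[C@](C)(CCO[Si](C)(C)C(C)(C)C)[C@H](CCSc1ccccc1)C(=O)OC | intermediate
12 | phenyl sulfoxide of 11 (mixture at sulfur) | O=C1CCC=C1CC[C@](C)(CCO[Si](C)(C)C(C)(C)C)[C@H](CCS(=O)c1ccccc1)C(=O)OC | intermediate
13 | methyl 2-ethenyl-3-[2-(tert-butyldimethylsilyloxy)ethyl]-3-methyl-5-(5-oxocyclopent-1-en-1-yl)pentanoate (stereocentres as in 8) | O=C1CCC=C1CC[C@](C)(CCO[Si](C)(C)C(C)(C)C)[C@H](C=C)C(=O)OC | intermediate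
14 | methyl 2-ethenyl-5-(5-hydroxy-5-isopropylcyclopent-1-en-1-yl)-3-[2-(tert-butyldimethylsilyloxy)ethyl]-3-methylpentanoate (mixture of carbinol epimers) | CC(C)C1(O)CCC=C1CC[C@](C)(CCO[Si](C)(C)C(C)(C)C)[C@H](C=C)C(=O)OC | intermediate
15 | methyl 2-ethenyl-3-[2-(tert-butyldimethylsilyloxy)ethyl]-3-methyl-5-(2-isopropylcyclopenta-1,3-dien-1-yl)pentanoate (reactive [1,5]-H-shift isomer) | CC(C)C1=C(CC[C@](C)(CCO[Si](C)(C)C(C)(C)C)[C@H](C=C)C(=O)OC)CC=C1 | intermediate
16 | Diels–Alder adduct: ring B exo-fused to the norbornene (C11=C12, isopropyl on C11), equatorial CO2CH3 on C5, axial CH3 and CH2CH2OTBS on C10 | CC(C)C1=C[C@@H]2C[C@H]3[C@H](C(=O)OC)[C@](C)(CC[C@@]31C2)CCO[Si](C)(C)C(C)(C)C | intermediate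
17 | C11 exo-hydroperoxide of 16 | CC(C)[C@]1(OO)C[C@@H]2C[C@H]3[C@H](C(=O)OC)[C@](C)(CC[C@@]31C2)CCO[Si](C)(C)C(C)(C)C | intermediate
18 | C11 exo tertiary alcohol (isopropyl endo), TBS ether, methyl ester | CC(C)[C@]1(O)C[C@@H]2C[C@H]3[C@H](C(=O)OC)[C@](C)(CC[C@@]31C2)CCO[Si](C)(C)C(C)(C)C | intermediate
19 | δ-hydroxy methyl ester (C2–OH) | CC(C)[C@]1(O)C[C@@H]2C[C@H]3[C@H](C(=O)OC)[C@](C)(CC[C@@]31C2)CCO | intermediate
20 | aldehyde (C2 = CHO) | CC(C)[C@]1(O)C[C@@H]2C[C@H]3[C@H](C(=O)OC)[C@](C)(CC[C@@]31C2)CC=O | intermediate
21 | α-bromo aldehyde (Br at C1) | CC(C)[C@]1(O)C[C@@H]2C[C@H]3[C@H](C(=O)OC)[C@](C)(CC[C@@]31C2)[C@@H](Br)C=O | intermediate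
22 | bromohydrin methyl ester (C1–Br, C2–OH) | CC(C)[C@]1(O)C[C@@H]2C[C@H]3[C@H](C(=O)OC)[C@](C)(CC[C@@]31C2)[C@@H](Br)CO | intermediate
23 | bromo δ-lactone (C4(=O)–O–C2, trans-fused to ring B, equatorial Br at C1) | CC(C)[C@]1(O)C[C@@H]2C[C@H]3[C@H]4[C@](C)(CC[C@@]31C2)[C@@H](Br)COC4=O | intermediate
24 | 2-methylene-oxane enol ether (exocyclic C4=C3H2) | CC(C)[C@]1(O)C[C@@H]2C[C@H]3[C@H]4[C@](C)(CC[C@@]31C2)[C@@H](Br)COC4=C | intermediate
25 | ring-A bromo ketone (C4=O, equatorial Br at C1) | CC(C)[C@]1(O)C[C@@H]2C[C@H]3[C@H]4[C@](C)(CC[C@@]31C2)[C@@H](Br)CCC4=O | intermediate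
26 | CNP0362628.1: (1S)-bromide, (4R)-methyl carbinol with axial OH, exo C11–OH with endo isopropyl | CC(C)[C@]1(O)C[C@@H]2C[C@H]3[C@H]4[C@](C)(CC[C@@]31C2)[C@@H](Br)CC[C@@]4(C)O | target

Total steps: 15. Longest linear sequence: 15 (from 1; 4 and 9 are purchased).

Steps most likely to fail

1. Step 14 (bears the label "Proposed new method:"). What may go wrong: the C2–O bond may not ionise under the aluminium Lewis acid; the exocyclic enol ether may isomerise to the endocyclic C4=C5 isomer; chloride may open the bromonium ion; or the tertiary C11 aluminium alkoxide may ionise and rearrange. Fallback with known chemistry, setting out from 24 and returning at 25: mild hydrolysis of the enol ether (oxalic acid, wet THF) should give the δ-hydroxy methyl ketone F1 (open form drawn). Selective sulfonylation of its primary alcohol (TsCl, pyridine) should give the tosylate F2. Kinetic deprotonation of the methyl ketone (LiHMDS, 2 equiv, THF, −78 °C) should then close ring A by a 6-(enolendo)-exo-tet enolate alkylation to 25, quenched cold so that the γ-bromo ketone is not deprotonated further.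

2. Step 8. What may go wrong: the [1,5]-hydrogen shifts populate several cyclopentadiene isomers, so dimerisation or cycloaddition through an unwanted isomer can compete; facial selectivity may erode at the temperature the unactivated dienophile needs; and the C5 vinyl group may migrate into conjugation with the ester. Fallback setting out from 14 and returning at 16: cross-metathesis of the terminal alkene with phenyl vinyl sulfone (second-generation Hoveyda–Grubbs catalyst, CH2Cl2, 40 °C) should give the (E)-vinyl sulfone carbinol F3. Dehydration (PPTS, toluene) gives the cyclopentadiene vinyl sulfone F4 (not isolated), whose activated dienophile should cyclise at or below 80 °C, tether exo and sulfonyl endo, to the sulfonyl adduct F5. Reductive desulfonylation (Na(Hg), Na2HPO4, MeOH) then gives 16.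

3. Step 12. What may go wrong: poor facial selectivity in the bromination of the hindered enamine next to the quaternary C10 (catalyst–substrate mismatch), or epimerisation of the α-bromo aldehyde before reduction. Fallback setting out from 20 and returning at 22 (and hence 23): Pinnick oxidation (NaClO2, NaH2PO4, 2-methylbut-2-ene) should give the carboxylic acid F6. N-Acylation of (R)-4-benzyl-1,3-oxazolidin-2-one (DCC, DMAP) gives the N-acyl oxazolidinone F7. Boron enolate formation (Bu2BOTf, i-Pr2NEt) and bromination with NBS under auxiliary control should give the α-bromo N-acyl oxazolidinone F8; the auxiliary enantiomer drawn is assumed to be the one that gives the required bromide. NaBH4 in THF–H2O removes the auxiliary reductively without touching the methyl ester and gives bromohydrin 22, which lactonises to 23 as in step 12.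

Further compounds
F1 | step 14 | δ-hydroxy methyl ketone (C2–OH, acetyl on C5, Br on C1) | CC(C)[C@]1(O)C[C@@H]2C[C@H]3[C@H](C(C)=O)[C@](C)(CC[C@@]31C2)[C@@H](Br)CO
F2 | step 14 | primary tosylate of F1 | CC(C)[C@]1(O)C[C@@H]2C[C@H]3[C@H](C(C)=O)[C@](C)(CC[C@@]31C2)[C@@H](Br)COS(=O)(=O)c4ccc(C)cc4
F3 | step 8 | (E)-vinyl sulfone carbinol (mixture of carbinol epimers) | CC(C)C1(O)CCC=C1CC[C@](C)(CCO[Si](C)(C)C(C)(C)C)[C@H](/C=C/S(=O)(=O)c1ccccc1)C(=O)OC
F4 | step 8 | cyclopentadiene vinyl sulfone (not isolated) | CC(C)C1=C(CC[C@](C)(CCO[Si](C)(C)C(C)(C)C)[C@H](/C=C/S(=O)(=O)c2ccccc2)C(=O)OC)CC=C1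
F5 | step 8 | Diels–Alder adduct with endo phenylsulfonyl on C14 | CC(C)C1=C[C@@H]2[C@H](S(=O)(=O)c4ccccc4)[C@H]3[C@H](C(=O)OC)[C@](C)(CC[C@@]31C2)CCO[Si](C)(C)C(C)(C)C
F6 | step 12 | carboxylic acid from 20 (C2 = CO2H) | CC(C)[C@]1(O)C[C@@H]2C[C@H]3[C@H](C(=O)OC)[C@](C)(CC[C@@]31C2)CC(=O)O
F7 | step 12 | N-acyl (R)-4-benzyl-1,3-oxazolidin-2-one | CC(C)[C@]1(O)C[C@@H]2C[C@H]3[C@H](C(=O)OC)[C@](C)(CC[C@@]31C2)CC(=O)N4[C@H](Cc5ccccc5)COC4=O
F8 | step 12 | α-bromo N-acyl oxazolidinone (Br at C1) | CC(C)[C@]1(O)C[C@@H]2C[C@H]3[C@H](C(=O)OC)[C@](C)(CC[C@@]31C2)[C@@H](Br)C(=O)N4[C@H](Cc5ccccc5)COC4=O
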